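**Strategy**

The C40 retro-polyene (carotenoid numbering) is cut at the sp2–sp2 single bond C12′–C11′ into a retinal-derived retro-polyenyne and a trienyl iodide that carries the saturated ring. Everything rests on that ring: its only stereocentre, the methyl-bearing C5′, is bonded to C6′, the ring carbon of the exocyclic C6′=C7′ alkene. A rhodium-catalysed asymmetric silylcarbocyclization of the acyclic 1,7-enyne 3,3-dimethyloct-7-en-1-yne forms the C5′–C6′ bond, the six-membered ring, the C5′ stereocentre and the alkene geometry in one operation: the alkyne supplies C6′ and C7′, the vinyl group supplies C5′ and its methyl, and silicon ends cis to C5′, where the polyene is attached later.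

Key step: step 4

Remark: unprimed numbers C1–C20 belong to the half with the cyclohexene ring and primed numbers to the half with the saturated ring; the target is read as (5′S,6E,6′E) and all-E in the chain. For step 4 the (R)-ligand is written on the assumption that it delivers the (S) centre; the (S)-ligand is used if the sense of induction is opposite.

**Route**

Step 1
Reactants: 1 isobutyronitrile; 2 5-bromopent-1-ene
Product: 4 2,2-dimethylhept-6-enenitrile, via lithiated isobutyronitrile 3 (not isolated)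
Conditions: LiN(i-Pr)2, THF, −78 °C; then 2, −78 °C to rt
Reagents that add atoms: none
Why: SN2 alkylation of the nitrile-stabilised tertiary carbanion with a primary bromide installs the quaternary gem-dimethyl carbon (future C1′) next to the carbon that becomes C6′.

Step 2
Reactants: 4 2,2-dimethylhept-6-enenitrile
Product: 6 2,2-dimethylhept-6-enal, via aluminium aldimine 5 (not isolated)
Conditions: i-Bu2AlH, CH2Cl2, −78 °C; then 1 M aq. HCl, 0 °C
Reagents that add atoms: water, O
Why: Partial reduction of the nitrile with i-Bu2AlH should stop at the N-aluminated aldimine, which is hydrolysed on work-up to the non-enolizable aldehyde (nitrile-to-aldehyde reduction).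

Step 3
Reactants: 6 2,2-dimethylhept-6-enal
Product: 7 3,3-dimethyloct-7-en-1-yne
Conditions: dimethyl (1-diazo-2-oxopropyl)phosphonate, K2CO3, MeOH, 0 °C to rt
Reagents that add atoms: dimethyl (1-diazo-2-oxopropyl)phosphonate, COP(=O)(OC)C(=[N+]=[N-])C(C)=O
Why: Seyferth–Gilbert homologation in the Ohira–Bestmann variant should convert the non-enolizable aldehyde into the terminal alkyne without touching the terminal alkene.

Step 4
Reactants: 7 3,3-dimethyloct-7-en-1-yne
Product: 8 benzyl(dimethyl){(E)-[(6S)-2,2,6-trimethylcyclohexylidene]methyl}silane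
Conditions: [Rh(cod)2]SbF6 (5 mol %), (R)-BIPHEMP (5 mol %), BnMe2SiH (3 equiv), ClCH2CH2Cl, 70 °C
Reagents that add atoms: benzyldimethylsilane, C[SiH](C)Cc1ccccc1
Why: Proposed new method: a cationic Rh–silyl species adds syn across the terminal alkyne (Si to C7′, Rh to C6′), the alkenyl–Rh bond then inserts the pendant vinyl group to form the C6′–C5′ bond, and Si–H oxidative addition followed by C–H reductive elimination turns the Rh–CH2 group into the C5′ methyl. The closest known reaction type is the Rh-catalysed silylcarbocyclization (cyclization/hydrosilylation) of 1,6-enynes, enantioselective with [Rh(cod)2]SbF6 and BIPHEMP, which gives five-membered rings; the extension proposed here is to a 1,7-enyne with a quaternary propargylic carbon and a six-membered ring. The ring closes in the 6-exo-trig mode, helped by the gem-dimethyl group (Thorpe–Ingold effect). The C5′ stereocentre is set by the chiral bisphosphine on rhodium, which selects the face of the vinyl group in the insertion step. The step needs cyclization to outrun plain hydrosilylation of the alkyne and E/Z isomerisation of the alkenylrhodium, which the gem-dimethyl group should favour, and it needs silicon on the terminal carbon, which the terminal alkyne secures. Because the addition is syn, silicon ends cis to C5′ and the hydrogen cis to C1′, which is the (E) geometry that C8′ must have in the target.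

Step 5
Reactants: 9 prop-2-yn-1-ol
Product: 11 (E)-3-iodo-2-methylprop-2-en-1-ol, via alkenylalane 10 (not isolated)
Conditions: Me3Al (3 equiv), Cp2ZrCl2 (25 mol %), CH2Cl2, 0 °C to rt; then I2, THF, −30 to 0 °C
Reagents that add atoms: trimethylaluminium, C[Al](C)C; iodine, II
Why: Zr-catalysed syn-methylalumination of the terminal alkyne (Negishi carboalumination) places methyl on the internal and aluminium on the terminal carbon, and iodinolysis of the C–Al bond with retention should give the (E)-iodide.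

Step 6
Reactants: 8 benzyl(dimethyl){(E)-[(6S)-2,2,6-trimethylcyclohexylidene]methyl}silane; 11 (E)-3-iodo-2-methylprop-2-en-1-ol
Product: 13 (2E,4E)-2-methyl-4-[(6S)-2,2,6-trimethylcyclohexylidene]but-2-en-1-ol, via alkenylsilanol 12 (not isolated)
Conditions: Bu4NF (2.5 equiv), THF, 0 °C; then 11, Pd2(dba)3·CHCl3 (2.5 mol %), rt
Reagents that add atoms: none
Why: In this Hiyama–Denmark cross-coupling fluoride cleaves the benzyl–Si bond to the alkenylsilanol, which transmetalates to the alkenylpalladium iodide formed from 11 with retention at both alkenes, so that C8′ ends cis to C5′; no carbonyl group is yet conjugated with the C5′–H, so the fluoride cannot epimerise it.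

Step 7
Reactants: 13 (2E,4E)-2-methyl-4-[(6S)-2,2,6-trimethylcyclohexylidene]but-2-en-1-ol
Product: 14 (2E,4E)-2-methyl-4-[(6S)-2,2,6-trimethylcyclohexylidene]but-2-enal
Conditions: MnO2, CH2Cl2, rt
Reagents that add atoms: none
Why: MnO2 should oxidise the allylic alcohol selectively to the dienal under neutral heterogeneous conditions (allylic oxidation), which avoids base-mediated enolisation towards C5′.

Step 8
Reactants: 14 (2E,4E)-2-methyl-4-[(6S)-2,2,6-trimethylcyclohexylidene]but-2-enal
Product: 15 (2E,3S)-2-[(2E,4E)-5-iodo-3-methylpenta-2,4-dien-1-ylidene]-1,1,3-trimethylcyclohexane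
Conditions: CHI3, CrCl2, THF, 0 °C, dark
Reagents that add atoms: iodoform, IC(I)I
Why: In the Takai olefination the gem-dichromium species from CHI3 and CrCl2 adds to the aldehyde and eliminates to the (E)-alkenyl iodide under conditions that are neither basic nor protic-acidic.

Step 9
Reactants: 16 all-trans-retinal
Product: 18 (2E,4E,6E,8E,10E)-5,9-dimethyl-11-(2,6,6-trimethylcyclohex-1-en-1-yl)undeca-2,4,6,8,10-pentaenal, via vinyl dioxolane 17 (not isolated)
Conditions: (1,3-dioxolan-2-ylmethyl)triphenylphosphonium bromide, KOt-Bu, THF, 0 °C to rt; then 1 M aq. HCl, THF, rt, dark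
Reagents that add atoms: (1,3-dioxolan-2-ylmethyl)triphenylphosphonium bromide, [Br-].C(C1OCCO1)[P+](c1ccccc1)(c1ccccc1)c1ccccc1; water, O
Why: A Wittig reaction with the two-carbon acetal ylide followed by acid hydrolysis, which should also equilibrate the new enal double bond to E, extends retinal by C15′ and C14′.

Step 10
Reactants: 18 (2E,4E,6E,8E,10E)-5,9-dimethyl-11-(2,6,6-trimethylcyclohex-1-en-1-yl)undeca-2,4,6,8,10-pentaenal
Product: 19 (4E,6E,8E,10E,12E)-7,11-dimethyl-13-(2,6,6-trimethylcyclohex-1-en-1-yl)trideca-4,6,8,10,12-pentaen-1-yn-3-ol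
Conditions: HC≡CMgBr, THF, −20 °C; aq. NH4Cl
Reagents that add atoms: ethynylmagnesium bromide, C#C[Mg]Br
Why: 1,2-Addition of the ethynyl Grignard reagent to the polyenal gives the secondary alcohol, racemic at a carbon that becomes sp2 in the next step.

Step 11
Reactants: 19 (4E,6E,8E,10E,12E)-7,11-dimethyl-13-(2,6,6-trimethylcyclohex-1-en-1-yl)trideca-4,6,8,10,12-pentaen-1-yn-3-ol
Product: 21 (6E)-6-[(2E,4E,6E,8E,10E)-3,7-dimethyltrideca-2,4,6,8,10-pentaen-12-yn-1-ylidene]-1,5,5-trimethylcyclohex-1-ene, via allylic mesylate 20 (not isolated)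
Conditions: Ms2O, Et3N, CH2Cl2, −40 to 0 °C, dark
Reagents that add atoms: none
Why: The polyenylic mesylate should ionise to a cation delocalised from C14′ to C5, and the amine removes H-4 at the ring end (E1-type vinylogous elimination, as in the dehydration of retinol to anhydroretinol), which shifts every double bond into the retro position with E geometry, while the alkyne side offers no proton to lose.

Step 12
Reactants: 21 (6E)-6-[(2E,4E,6E,8E,10E)-3,7-dimethyltrideca-2,4,6,8,10-pentaen-12-yn-1-ylidene]-1,5,5-trimethylcyclohex-1-ene; 15 (2E,3S)-2-[(2E,4E)-5-iodo-3-methylpenta-2,4-dien-1-ylidene]-1,1,3-trimethylcyclohexane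
Product: 23 (5′S,6E,6′E)-4,5′-retro-β,β-carotene, via alkenylalane 22 (not isolated)
Conditions: Me3Al, Cp2ZrCl2 (25 mol %), ClCH2CH2Cl, rt; volatiles removed; then 15, ZnCl2 (cat.), Pd2(dba)3 (2.5 mol %), P(2-furyl)3, THF, rt, dark
Reagents that add atoms: trimethylaluminium, C[Al](C)C
Why: Zr-catalysed syn-methylalumination of the terminal alkyne (Negishi carboalumination) creates the C13′ methyl and the (E)-alkenylalane at C12′, and Pd-catalysed, ZnCl2-promoted cross-coupling with the alkenyl iodide (Negishi coupling) should form the C12′–C11′ bond with retention at both partners.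

**Compound list**

1 | isobutyronitrile | CC(C)C#N | starting material
2 | 5-bromopent-1-ene | BrCCCC=C | starting material
3 | lithiated isobutyronitrile (N-lithio ketenimine form) | CC(C)=C=N[Li] | intermediate
4 | 2,2-dimethylhept-6-enenitrile | N#CC(C)(C)CCCC=C | intermediate
5 | N-(diisobutylaluminio) aldimine of 2,2-dimethylhept-6-enal | CC(C)C[Al](CC(C)C)N=CC(C)(C)CCCC=C | intermediate
6 | 2,2-dimethylhept-6-enal | O=CC(C)(C)CCCC=C | intermediate
7 | 3,3-dimethyloct-7-en-1-yne | C#CC(C)(C)CCCC=C | intermediate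
8 | benzyl(dimethyl){(E)-[(6S)-2,2,6-trimethylcyclohexylidene]methyl}silane | C[Si](C)(Cc1ccccc1)/C=C1\[C@@H](C)CCCC1(C)C | intermediate
9 | prop-2-yn-1-ol | OCC#C | starting material
10 | dimethylaluminium (E)-3-(dimethylalumanyl)-2-methylprop-2-en-1-olate | C[Al](C)/C=C(\C)CO[Al](C)C | intermediate
11 | (E)-3-iodo-2-methylprop-2-en-1-ol | OC/C(C)=C/I | intermediate
12 | dimethyl{(E)-[(6S)-2,2,6-trimethylcyclohexylidene]methyl}silanol | C[Si](C)(O)/C=C1\[C@@H](C)CCCC1(C)C | intermediate
13 | (2E,4E)-2-methyl-4-[(6S)-2,2,6-trimethylcyclohexylidene]but-2-en-1-ol | OC/C(C)=C/C=C1\[C@@H](C)CCCC1(C)C | intermediate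
14 | (2E,4E)-2-methyl-4-[(6S)-2,2,6-trimethylcyclohexylidene]but-2-enal | O=C/C(C)=C/C=C1\[C@@H](C)CCCC1(C)C | intermediate
15 | (2E,3S)-2-[(2E,4E)-5-iodo-3-methylpenta-2,4-dien-1-ylidene]-1,1,3-trimethylcyclohexane | I/C=C/C(C)=C/C=C1\[C@@H](C)CCCC1(C)C | intermediate
16 | all-trans-retinal | CC1=C(/C=C/C(C)=C/C=C/C(C)=C/C=O)C(C)(C)CCC1 | starting material
17 | 2-[(3E,5E,7E,9E)-4,8-dimethyl-10-(2,6,6-trimethylcyclohex-1-en-1-yl)deca-1,3,5,7,9-pentaen-1-yl]-1,3-dioxolane (new double bond E/Z) | CC1=C(/C=C/C(C)=C/C=C/C(C)=C/C=CC2OCCO2)C(C)(C)CCC1 | intermediate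
18 | (2E,4E,6E,8E,10E)-5,9-dimethyl-11-(2,6,6-trimethylcyclohex-1-en-1-yl)undeca-2,4,6,8,10-pentaenal | CC1=C(/C=C/C(C)=C/C=C/C(C)=C/C=C/C=O)C(C)(C)CCC1 | intermediate
19 | (4E,6E,8E,10E,12E)-7,11-dimethyl-13-(2,6,6-trimethylcyclohex-1-en-1-yl)trideca-4,6,8,10,12-pentaen-1-yn-3-ol (racemic at C3) | CC1=C(/C=C/C(C)=C/C=C/C(C)=C/C=C/C(O)C#C)C(C)(C)CCC1 | intermediate
20 | methanesulfonate of 19 | CC1=C(/C=C/C(C)=C/C=C/C(C)=C/C=C/C(OS(C)(=O)=O)C#C)C(C)(C)CCC1 | intermediate
21 | (6E)-6-[(2E,4E,6E,8E,10E)-3,7-dimethyltrideca-2,4,6,8,10-pentaen-12-yn-1-ylidene]-1,5,5-trimethylcyclohex-1-ene | CC1=CCCC(C)(C)\C1=C/C=C(C)/C=C/C=C(C)/C=C/C=C/C#C | intermediate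
22 | (E)-alkenyl(dimethyl)alane from syn-methylalumination of 21 (Al on C12′, new methyl on C13′) | CC1=CCCC(C)(C)\C1=C/C=C(C)/C=C/C=C(C)/C=C/C=C/C(C)=C/[Al](C)C | intermediate
23 | (5′S,6E,6′E)-4,5′-retro-β,β-carotene (CNP0257724.1) | CC1=CCCC(C)(C)\C1=C/C=C(C)/C=C/C=C(C)/C=C/C=C/C(C)=C/C=C/C(C)=C/C=C1\[C@@H](C)CCCC1(C)C | target

**Count and risks**

Total step count: 12. Longest linear sequence: 8 steps (1, 2, 3, 4, 6, 7, 8, 12).

Steps most likely to fail:

1. Step 4 (bears the label). After silylrhodation the alkenylrhodium may be intercepted by Si–H before the six-membered ring closes (plain hydrosilylation), or the vinyl group may insert with poor facial selectivity. The fallback uses known chemistry and makes the same C5′–C6′ ring bond by a stereospecific SN2 reaction; it sets out from 2 and 11 and returns at 13.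
   - Bromide 2 is converted with Mg into pent-4-en-1-ylmagnesium bromide F1, which adds (CuI cat., Me3SiCl, THF) to commercial ethyl 3-methylbut-2-enoate to give ethyl 3,3-dimethyloct-7-enoate F2.
   - Tsuji–Wacker oxidation (PdCl2, CuCl, O2, DMF/H2O) gives ethyl 3,3-dimethyl-7-oxooctanoate F3.
   - An (R)-selective ketoreductase (NADPH, i-PrOH) gives ethyl (7R)-7-hydroxy-3,3-dimethyloctanoate F4, and TsCl/pyridine gives ethyl (7R)-3,3-dimethyl-7-(tosyloxy)octanoate F5.
   - KN(SiMe3)2 in THF closes the ring by intramolecular ester-enolate alkylation (6-exo-tet, inversion at C5′) to ethyl (6S)-2,2,6-trimethylcyclohexane-1-carboxylate F6.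
   - i-Bu2AlH at −78 °C gives (6S)-2,2,6-trimethylcyclohexane-1-carbaldehyde F7.
   - Tf2O with 2,6-di-tert-butyl-4-methylpyridine gives (E)-[(6S)-2,2,6-trimethylcyclohexylidene]methyl trifluoromethanesulfonate F8. The triflate group should prefer the side of the CH(CH3) carbon, and the Z isomer would be removed by chromatography.
   - Iodide 11 is converted (NaH; t-BuLi; Bu3SnCl) into (E)-2-methyl-3-(tributylstannyl)prop-2-en-1-ol F9, and Stille coupling of F8 with F9 (Pd(PPh3)4, LiCl, THF, 60 °C) gives 13.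

2. Step 11. The delocalised cation may lose a proton from a methyl group (C18, C19 or C20) instead of C4, or be captured and oligomerise. The fallback sets out from 19 and returns at 21. Acetylation (Ac2O, pyridine, DMAP) gives (4E,6E,8E,10E,12E)-7,11-dimethyl-13-(2,6,6-trimethylcyclohex-1-en-1-yl)trideca-4,6,8,10,12-pentaen-1-yn-3-yl acetate F10. Pd(PPh3)4 (5 mol %) with Et3N in THF at 50 °C ionises it to a polyenyl π-allyl complex of palladium (zerovalent palladium, Tsuji–Trost-type elimination), which should lose H-4 by β-hydride elimination at the ring end to give 21 without a free carbocation.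

3. Step 12. The retro-polyene may isomerise or decompose under the Lewis-acidic methylalumination conditions, or the terminal alkyne may be metalated instead of carbometalated. The fallback sets out from 19 and 14 and returns at 23.
   - Methylalumination is moved to the more robust carbinol: 19 with Me3Al/Cp2ZrCl2 gives the alkenylalane alkoxide F11, and iodinolysis gives (1E,4E,6E,8E,10E,12E)-1-iodo-2,7,11-trimethyl-13-(2,6,6-trimethylcyclohex-1-en-1-yl)trideca-1,4,6,8,10,12-hexaen-3-ol F12.
   - Ms2O/Et3N converts F12 through its methanesulfonate F13 into the retro-polyenyl iodide (6E)-6-[(2E,4E,6E,8E,10E,12E)-13-iodo-3,7,12-trimethyltrideca-2,4,6,8,10,12-hexaen-1-ylidene]-1,5,5-trimethylcyclohex-1-ene F14.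
   - Aldehyde 14 is converted by Takai–Utimoto olefination (Cl2CHB(pin), CrCl2, LiI, THF) into the (E)-trienylboronic acid pinacol ester F15.
   - Suzuki–Miyaura coupling of F14 with F15 (Pd(PPh3)4, aq. K3PO4, THF, rt, dark) gives 23.

Further compounds
F1 | step 4 | pent-4-en-1-ylmagnesium bromide | C=CCCC[Mg]Br
F2 | step 4 | ethyl 3,3-dimethyloct-7-enoate | CCOC(=O)CC(C)(C)CCCC=C
F3 | step 4 | ethyl 3,3-dimethyl-7-oxooctanoate | CCOC(=O)CC(C)(C)CCCC(C)=O
F4 | step 4 | ethyl (7R)-7-hydroxy-3,3-dimethyloctanoate | CCOC(=O)CC(C)(C)CCC[C@@H](C)O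
F5 | step 4 | ethyl (7R)-3,3-dimethyl-7-(tosyloxy)octanoate | CCOC(=O)CC(C)(C)CCC[C@@H](C)OS(=O)(=O)c1ccc(C)cc1
F6 | step 4 | ethyl (6S)-2,2,6-trimethylcyclohexane-1-carboxylate (C1 epimers) | CCOC(=O)C1[C@@H](C)CCCC1(C)C
F7 | step 4 | (6S)-2,2,6-trimethylcyclohexane-1-carbaldehyde (C1 epimers) | O=CC1[C@@H](C)CCCC1(C)C
F8 | step 4 | (E)-[(6S)-2,2,6-trimethylcyclohexylidene]methyl trifluoromethanesulfonate | O=S(=O)(O/C=C1\[C@@H](C)CCCC1(C)C)C(F)(F)F
F9 | step 4 | (E)-2-methyl-3-(tributylstannyl)prop-2-en-1-ol | CCCC[Sn](CCCC)(CCCC)/C=C(\C)CO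
F10 | step 11 | (4E,6E,8E,10E,12E)-7,11-dimethyl-13-(2,6,6-trimethylcyclohex-1-en-1-yl)trideca-4,6,8,10,12-pentaen-1-yn-3-yl acetate | CC1=C(/C=C/C(C)=C/C=C/C(C)=C/C=C/C(OC(C)=O)C#C)C(C)(C)CCC1
F11 | step 12 | alkenylalane alkoxide from syn-methylalumination of 19 | CC1=C(/C=C/C(C)=C/C=C/C(C)=C/C=C/C(O[Al](C)C)/C(C)=C/[Al](C)C)C(C)(C)CCC1
F12 | step 12 | (1E,4E,6E,8E,10E,12E)-1-iodo-2,7,11-trimethyl-13-(2,6,6-trimethylcyclohex-1-en-1-yl)trideca-1,4,6,8,10,12-hexaen-3-ol | CC1=C(/C=C/C(C)=C/C=C/C(C)=C/C=C/C(O)/C(C)=C/I)C(C)(C)CCC1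
F13 | step 12 | methanesulfonate of F12 | CC1=C(/C=C/C(C)=C/C=C/C(C)=C/C=C/C(OS(C)(=O)=O)/C(C)=C/I)C(C)(C)CCC1
F14 | step 12 | (6E)-6-[(2E,4E,6E,8E,10E,12E)-13-iodo-3,7,12-trimethyltrideca-2,4,6,8,10,12-hexaen-1-ylidene]-1,5,5-trimethylcyclohex-1-ene | CC1=CCCC(C)(C)\C1=C/C=C(C)/C=C/C=C(C)/C=C/C=C/C(C)=C/I
F15 | step 12 | 4,4,5,5-tetramethyl-2-{(1E,3E)-3-methyl-5-[(2E,6S)-2,2,6-trimethylcyclohexylidene]penta-1,3-dien-1-yl}-1,3,2-dioxaborolane | CC1(C)OB(/C=C/C(C)=C/C=C2\[C@@H](C)CCCC2(C)C)OC1(C)C
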